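**Retrosynthetic overview**
1. The strategy rests on the spiro carbon: it lies between C(CH3)2 and the C(=CH2) carbon of ring A (a masked ketone) and carries the CH2–CH2 arm that ends at the C(CH3)(OH) carbon of ring B. This is the 1,5-dioxygenated pattern that a de Mayo reaction draws across a 1,1-disubstituted alkene.
2. Target 24 ⇐ desilylation, methylenation of the ring A ketone, MeTi(OiPr)3 addition and α-chlorination ⇐ spiro enone 18 ⇐ aldol condensation of keto aldehyde 16 (ring B).
3. 16 ⇐ acetal 15 ⇐ enol–alkene [2+2] photocycloaddition and retro-aldol of 1,3-diketone 13 (ring A, quaternary carbon, oxobutyl arm).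
4. 13 ⇐ pentane-2,4-dione dianion + (S)-α-bromoaldehyde 9 (anti bromohydrin) ⇐ 3,3-dimethylglutaric anhydride + formaldehyde.
5. Ring order: ring A in step 10, ring B in step 12.

Key step: step 10

Assumption: the (S)-diarylprolinol silyl ether is taken to shield one face of the E-enamine of 8 so that bromine enters to give (S)-9, as in related α-heterofunctionalisations; if the sense were opposite, the (R)-catalyst would be used.

**Route**

Step 1
Reactants: 1 3,3-dimethylglutaric anhydride
Product: 2 5-methoxy-3,3-dimethyl-5-oxopentanoic acid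
Conditions: MeOH, DMAP (5 mol %), 65 °C
Reagents that add atoms: methanol (SMILES CO)
Why: Alcoholysis of the symmetric cyclic anhydride opens it to a single half ester.

Step 2
Reactants: 2 5-methoxy-3,3-dimethyl-5-oxopentanoic acid
Product: 3 methyl 5-hydroxy-3,3-dimethylpentanoate
Conditions: BH3·SMe2 (1.1 equiv), THF, 0 °C → rt; MeOH quench
Reagents that add atoms: none
Why: Borane reduces the carboxylic acid through its acyloxyborane far faster than the ester, so only the acid terminus should become the primary alcohol (chemoselective borane reduction).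

Step 3
Reactants: 3 methyl 5-hydroxy-3,3-dimethylpentanoate (crude, used at once)
Product: 4 methyl 3,3-dimethyl-5-oxopentanoate
Conditions: TEMPO (10 mol %), PhI(OAc)2 (1.1 equiv), CH2Cl2, rt
Reagents that add atoms: none
Why: Oxoammonium-mediated oxidation stops at the aldehyde and should be fast enough to outrun lactonisation of the hydroxy ester.

Step 4
Reactants: 4 methyl 3,3-dimethyl-5-oxopentanoate; 5 formaldehyde
Product: 6 methyl 4-formyl-3,3-dimethylpent-4-enoate
Conditions: 37% aq. CH2O, pyrrolidine (10 mol %), EtCO2H (10 mol %), i-PrOH, 45 °C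
Reagents that add atoms: none
Why: Mannich condensation of the aldehyde enamine with formaldehyde, then β-elimination of the amine, should give the 2-substituted acrolein (organocatalytic α-methylenation); only the aldehyde α-carbon forms an enamine.

Step 5
Reactants: 6 methyl 4-formyl-3,3-dimethylpent-4-enoate
Product: 7 methyl 4-(dimethoxymethyl)-3,3-dimethylpent-4-enoate
Conditions: HC(OMe)3, MeOH, NH4NO3 (cat.), rt
Reagents that add atoms: trimethyl orthoformate (SMILES COC(OC)OC)
Why: Orthoester-driven acetalisation under a very weak acid converts enals into dimethyl acetals without conjugate addition of methanol and leaves the ester alone.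

Step 6
Reactants: 7 methyl 4-(dimethoxymethyl)-3,3-dimethylpent-4-enoate
Product: 8 4-(dimethoxymethyl)-3,3-dimethylpent-4-enal
Conditions: iBu2AlH (1.05 equiv), CH2Cl2, −78 °C; aq. KNaC4H4O6
Reagents that add atoms: none
Why: At −78 °C the aluminium hemiacetal from hydride addition persists until work-up, so the ester should stop at the aldehyde with acetal and alkene untouched (partial ester reduction).

Step 7
Reactants: 8 4-(dimethoxymethyl)-3,3-dimethylpent-4-enal
Product: 9 (2S)-2-bromo-4-(dimethoxymethyl)-3,3-dimethylpent-4-enal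
Conditions: (S)-2-{bis[3,5-bis(trifluoromethyl)phenyl](trimethylsilyloxy)methyl}pyrrolidine (20 mol %), PhCO2H (20 mol %), 4,4-dibromo-2,6-di-tert-butylcyclohexa-2,5-dien-1-one (1.1 equiv), CH2Cl2/pentane, −40 °C; cold filtration through SiO2, used at once
Reagents that add atoms: 4,4-dibromo-2,6-di-tert-butylcyclohexa-2,5-dien-1-one (SMILES CC(C)(C)C1=CC(Br)(Br)C=C(C(C)(C)C)C1=O)
Why: In this enamine-catalysed α-bromination the E-enamine is brominated on the face away from the diaryl(silyloxy)methyl group of the catalyst, which sets the (S) C–Br centre, and the adjacent quaternary carbon should slow re-enolisation of the product.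

Step 8
Reactants: 9 (2S)-2-bromo-4-(dimethoxymethyl)-3,3-dimethylpent-4-enal; 10 pentane-2,4-dione
Product: 11 (6R,7S)-7-bromo-9-(dimethoxymethyl)-6-hydroxy-8,8-dimethyldec-9-ene-2,4-dione
Conditions: 10, LiN(iPr)2 (2.1 equiv), THF, 0 °C; then 9, −78 °C; AcOH, −78 °C
Reagents that add atoms: none
Why: The diketone dianion reacts at its terminal carbon in an aldol addition, and Cornforth (polar Felkin–Anh) approach past the α-hydrogen with C–Br opposed to C=O should give the 1,2-anti bromohydrin, that is the (6R) carbinol from the (7S) bromide.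

Step 9
Reactants: 11 (6R,7S)-7-bromo-9-(dimethoxymethyl)-6-hydroxy-8,8-dimethyldec-9-ene-2,4-dione
Product: 13 (6R,7S)-7-bromo-6-[(tert-butyldimethylsilyl)oxy]-9-(dimethoxymethyl)-8,8-dimethyldec-9-ene-2,4-dione, via bis-silylated enol ether 12 (not isolated)
Conditions: TBSOTf (2.5 equiv), 2,6-lutidine, CH2Cl2, −78 → 0 °C; then K2CO3 (0.2 equiv), MeOH, 0 °C
Reagents that add atoms: tert-butyldimethylsilyl triflate (SMILES CC(C)(C)[Si](C)(C)OS(=O)(=O)C(F)(F)F)
Why: The silyl triflate caps the hindered secondary alcohol and also the diketone enol oxygen, and brief methanolysis removes only the labile enol silyl ether to return the free 1,3-diketone (silyl ether protection).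

Step 10
Reactants: 13 (6R,7S)-7-bromo-6-[(tert-butyldimethylsilyl)oxy]-9-(dimethoxymethyl)-8,8-dimethyldec-9-ene-2,4-dione
Product: 15 (2S,4S,5R)-4-bromo-5-[(tert-butyldimethylsilyl)oxy]-2-(dimethoxymethyl)-3,3-dimethyl-2-(3-oxobutyl)cyclohexan-1-one, via cyclobutanol photoadduct 14 (not isolated)
Conditions: hν (medium-pressure Hg lamp, Pyrex, λ > 290 nm), degassed cyclohexane (5 mM), 15 °C; then SiO2, CH2Cl2, rt
Reagents that add atoms: none
Why: Light above 290 nm is absorbed only by the hydrogen-bonded enol of the 1,3-diketone (C–Br is transparent there), and the excited enol C=C should add stepwise through a 1,4-diradical to the tethered 1,1-disubstituted alkene to give the cis-fused bicyclo[4.2.0]octan-1-ol 14, whose β-hydroxy ketone unit opens by strain-driven retro-aldol to the 1,5-diketone 15. The closest known reaction type is the intramolecular de Mayo reaction (enol–alkene [2+2] photocycloaddition followed by retro-aldol). Ring A closes in the 6-exo mode by bonding the enol carbinol carbon (C4 of 13) to the fully substituted alkene carbon (C9), and the transient cyclobutane closes by diradical recombination between C3 and C10 and is then opened, so that the C10–C3 bond becomes the start of the oxobutyl arm. The one new stereocentre, the quaternary carbon, is set by the two existing centres: in the chair-like fold of the tether the enol should pair with the alkene on the face not occupied by bromine and the silyloxy group, because closure on their face would press the cyclobutane methylene against C–Br or the enol carbon against the axial silyloxy group and axial methyl, and this leaves the acetal arm cis to Br and OSi. The step needs straight rather than crossed regiochemistry, which the four-atom tether with its gem-dimethyl group secures by making the six-membered closure the only unstrained one, and it needs selective excitation, which the Pyrex cut-off and the strong enol absorption provide.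

Step 11
Reactants: 15 (2S,4S,5R)-4-bromo-5-[(tert-butyldimethylsilyl)oxy]-2-(dimethoxymethyl)-3,3-dimethyl-2-(3-oxobutyl)cyclohexan-1-one
Product: 16 (1S,3S,4R)-3-bromo-4-[(tert-butyldimethylsilyl)oxy]-2,2-dimethyl-6-oxo-1-(3-oxobutyl)cyclohexane-1-carbaldehyde
Conditions: TsOH·H2O (0.2 equiv), acetone/H2O (20:1), rt
Reagents that add atoms: water (SMILES O)
Why: Acid-catalysed acetal hydrolysis frees the aldehyde, which has no α-hydrogen and so cannot scramble the quaternary centre, while the secondary silyl ether and the bromide should tolerate the dilute acid.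

Step 12
Reactants: 16 (1S,3S,4R)-3-bromo-4-[(tert-butyldimethylsilyl)oxy]-2,2-dimethyl-6-oxo-1-(3-oxobutyl)cyclohexane-1-carbaldehyde
Product: 18 (3R,4S,6R)-4-bromo-3-[(tert-butyldimethylsilyl)oxy]-5,5-dimethylspiro[5.5]undec-7-ene-1,9-dione, via aldol 17 (not isolated)
Conditions: pyrrolidine (0.3 equiv), AcOH (0.3 equiv), toluene, 40 °C
Reagents that add atoms: none
Why: In this intramolecular aldol condensation the enamine of the unhindered methyl ketone attacks the more electrophilic aldehyde in a six-membered closure and the aldol dehydrates to the spiro enone, while the ring A ketone, screened by the quaternary carbon, should form no enamine under the buffered conditions and so keeps its β-silyloxy group.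

Step 13
Reactants: 18 (3R,4S,6R)-4-bromo-3-[(tert-butyldimethylsilyl)oxy]-5,5-dimethylspiro[5.5]undec-7-ene-1,9-dione
Product: 19 (3R,4S,6R)-4-bromo-3-[(tert-butyldimethylsilyl)oxy]-5,5-dimethyl-9-[(triethylsilyl)oxy]spiro[5.5]undec-8-en-1-one
Conditions: Et3SiH (1.5 equiv), RhCl(PPh3)3 (2 mol %), benzene, 50 °C
Reagents that add atoms: triethylsilane (SMILES CC[SiH](CC)CC)
Why: Rhodium-catalysed 1,4-hydrosilylation of the enone with a monohydrosilane gives the silyl enol ether regiospecifically on the side of the former C=C, which marks the carbon to be chlorinated and distinguishes it from the other α-methylene of ring B; the hindered ring A ketone and C–Br should not react.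

Step 14
Reactants: 19 (3R,4S,6R)-4-bromo-3-[(tert-butyldimethylsilyl)oxy]-5,5-dimethyl-9-[(triethylsilyl)oxy]spiro[5.5]undec-8-en-1-one
Product: 21 (3R,4S,6R,8S)-4-bromo-3-[(tert-butyldimethylsilyl)oxy]-8-chloro-5,5-dimethylspiro[5.5]undecane-1,9-dione, via epimeric chloroketone 20 (not isolated)
Conditions: NCS (1.05 equiv), THF, 0 °C; then Bu4NCl (0.3 equiv), acetone, rt
Reagents that add atoms: N-chlorosuccinimide (SMILES O=C1CCC(=O)N1Cl)
Why: Electrophilic chlorination of the silyl enol ether puts chlorine on the marked α-carbon, expected mainly anti to the axial ring A carbonyl branch of the spiro carbon, and degenerate SN2 chloride exchange at the α-keto carbon should funnel any epimer 20 to the more stable 21, in which Cl and the CMe2 branch are both equatorial on ring B.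

Step 15
Reactants: 21 (3R,4S,6R,8S)-4-bromo-3-[(tert-butyldimethylsilyl)oxy]-8-chloro-5,5-dimethylspiro[5.5]undecane-1,9-dione
Product: 22 (3R,4S,6R,8S,9R)-4-bromo-3-[(tert-butyldimethylsilyl)oxy]-8-chloro-9-hydroxy-5,5,9-trimethylspiro[5.5]undecan-1-one
Conditions: preformed MeTi(OiPr)3 (3 equiv), Et2O, −20 °C → rt
Reagents that add atoms: methyltitanium triisopropoxide (SMILES C[Ti](OC(C)C)(OC(C)C)OC(C)C)
Why: The non-basic organotitanium reagent should add only to the activated α-chloro ketone (the ring A ketone is too hindered) and deliver methyl along the equatorial trajectory of the locked chair, giving the axial tertiary alcohol cis to the equatorial chlorine.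

Step 16
Reactants: 22 (3R,4S,6R,8S,9R)-4-bromo-3-[(tert-butyldimethylsilyl)oxy]-8-chloro-9-hydroxy-5,5,9-trimethylspiro[5.5]undecan-1-one
Product: 23 (2S,3R,6S,8S,9R)-8-bromo-9-[(tert-butyldimethylsilyl)oxy]-2-chloro-3,7,7-trimethyl-11-methylidenespiro[5.5]undecan-3-ol
Conditions: Zn/CH2Br2/TiCl4 (prepared in THF, aged at 5 °C, excess), CH2Cl2, 0 °C → rt
Reagents that add atoms: dibromomethane (SMILES BrCBr)
Why: The Lombardo methylenation uses a non-basic zinc/titanium methylene reagent that olefinates hindered, enolisable ketones without β-elimination or epimerisation and tolerates the free tertiary alcohol at the cost of extra reagent.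

Step 17
Reactants: 23 (2S,3R,6S,8S,9R)-8-bromo-9-[(tert-butyldimethylsilyl)oxy]-2-chloro-3,7,7-trimethyl-11-methylidenespiro[5.5]undecan-3-ol
Product: 24 (2S,3R,6S,8S,9R)-2-bromo-8-chloro-1,1,9-trimethyl-5-methylidenespiro[5.5]undecane-3,9-diol (CNP0121782.1)
Conditions: HF·pyridine, pyridine, THF, 0 °C → rt
Reagents that add atoms: none
Why: Buffered fluoride cleaves the secondary silyl ether through Si–F bond formation without a basic alkoxide stage, so the two cis-halohydrins and the exocyclic alkene should be left intact (fluoride desilylation).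

**Compound list**
1 | 3,3-dimethylglutaric anhydride | CC1(C)CC(=O)OC(=O)C1 | starting material
2 | 5-methoxy-3,3-dimethyl-5-oxopentanoic acid | COC(=O)CC(C)(C)CC(=O)O | intermediate
3 | methyl 5-hydroxy-3,3-dimethylpentanoate | COC(=O)CC(C)(C)CCO | intermediate
4 | methyl 3,3-dimethyl-5-oxopentanoate | COC(=O)CC(C)(C)CC=O | intermediate
5 | formaldehyde | C=O | starting material
6 | methyl 4-formyl-3,3-dimethylpent-4-enoate | COC(=O)CC(C)(C)C(=C)C=O | intermediate
7 | methyl 4-(dimethoxymethyl)-3,3-dimethylpent-4-enoate | COC(=O)CC(C)(C)C(=C)C(OC)OC | intermediate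
8 | 4-(dimethoxymethyl)-3,3-dimethylpent-4-enal | O=CCC(C)(C)C(=C)C(OC)OC | intermediate
9 | (2S)-2-bromo-4-(dimethoxymethyl)-3,3-dimethylpent-4-enal | O=C[C@@H](Br)C(C)(C)C(=C)C(OC)OC | intermediate
10 | pentane-2,4-dione | CC(=O)CC(C)=O | starting material
11 | (6R,7S)-7-bromo-9-(dimethoxymethyl)-6-hydroxy-8,8-dimethyldec-9-ene-2,4-dione | CC(=O)CC(=O)C[C@@H](O)[C@@H](Br)C(C)(C)C(=C)C(OC)OC | intermediate
12 | (6R,7S)-7-bromo-2,6-bis[(tert-butyldimethylsilyl)oxy]-9-(dimethoxymethyl)-8,8-dimethyldeca-2,9-dien-4-one (enol ether isomers, one shown) | CC(O[Si](C)(C)C(C)(C)C)=CC(=O)C[C@@H](O[Si](C)(C)C(C)(C)C)[C@@H](Br)C(C)(C)C(=C)C(OC)OC | intermediate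
13 | (6R,7S)-7-bromo-6-[(tert-butyldimethylsilyl)oxy]-9-(dimethoxymethyl)-8,8-dimethyldec-9-ene-2,4-dione | CC(=O)CC(=O)C[C@@H](O[Si](C)(C)C(C)(C)C)[C@@H](Br)C(C)(C)C(=C)C(OC)OC | intermediate
14 | 1-[(1R,3R,4S,6R)-4-bromo-3-[(tert-butyldimethylsilyl)oxy]-6-(dimethoxymethyl)-1-hydroxy-5,5-dimethylbicyclo[4.2.0]octan-8-yl]ethan-1-one (cis-fused, acetyl epimers) | O[C@@]12C[C@@H](O[Si](C)(C)C(C)(C)C)[C@@H](Br)C(C)(C)[C@]1(C(OC)OC)CC2C(C)=O | intermediate
15 | (2S,4S,5R)-4-bromo-5-[(tert-butyldimethylsilyl)oxy]-2-(dimethoxymethyl)-3,3-dimethyl-2-(3-oxobutyl)cyclohexan-1-one | O=C1C[C@@H](O[Si](C)(C)C(C)(C)C)[C@@H](Br)C(C)(C)[C@@]1(CCC(C)=O)C(OC)OC | intermediate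
16 | (1S,3S,4R)-3-bromo-4-[(tert-butyldimethylsilyl)oxy]-2,2-dimethyl-6-oxo-1-(3-oxobutyl)cyclohexane-1-carbaldehyde | O=C1C[C@@H](O[Si](C)(C)C(C)(C)C)[C@@H](Br)C(C)(C)[C@@]1(CCC(C)=O)C=O | intermediate
17 | (3R,4S,6S)-4-bromo-3-[(tert-butyldimethylsilyl)oxy]-7-hydroxy-5,5-dimethylspiro[5.5]undecane-1,9-dione (C7 epimers) | O=C1C[C@@H](O[Si](C)(C)C(C)(C)C)[C@@H](Br)C(C)(C)[C@]12CCC(=O)CC2O | intermediate
18 | (3R,4S,6R)-4-bromo-3-[(tert-butyldimethylsilyl)oxy]-5,5-dimethylspiro[5.5]undec-7-ene-1,9-dione | O=C1C[C@@H](O[Si](C)(C)C(C)(C)C)[C@@H](Br)C(C)(C)[C@]12CCC(=O)C=C2 | intermediate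
19 | (3R,4S,6R)-4-bromo-3-[(tert-butyldimethylsilyl)oxy]-5,5-dimethyl-9-[(triethylsilyl)oxy]spiro[5.5]undec-8-en-1-one | O=C1C[C@@H](O[Si](C)(C)C(C)(C)C)[C@@H](Br)C(C)(C)[C@]12CCC(O[Si](CC)(CC)CC)=CC2 | intermediate
20 | (3R,4S,6R,8R)-4-bromo-3-[(tert-butyldimethylsilyl)oxy]-8-chloro-5,5-dimethylspiro[5.5]undecane-1,9-dione | O=C1C[C@@H](O[Si](C)(C)C(C)(C)C)[C@@H](Br)C(C)(C)[C@]12CCC(=O)[C@H](Cl)C2 | intermediate
21 | (3R,4S,6R,8S)-4-bromo-3-[(tert-butyldimethylsilyl)oxy]-8-chloro-5,5-dimethylspiro[5.5]undecane-1,9-dione | O=C1C[C@@H](O[Si](C)(C)C(C)(C)C)[C@@H](Br)C(C)(C)[C@]12CCC(=O)[C@@H](Cl)C2 | intermediate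
22 | (3R,4S,6R,8S,9R)-4-bromo-3-[(tert-butyldimethylsilyl)oxy]-8-chloro-9-hydroxy-5,5,9-trimethylspiro[5.5]undecan-1-one | O=C1C[C@@H](O[Si](C)(C)C(C)(C)C)[C@@H](Br)C(C)(C)[C@]12CC[C@@](C)(O)[C@@H](Cl)C2 | intermediate
23 | (2S,3R,6S,8S,9R)-8-bromo-9-[(tert-butyldimethylsilyl)oxy]-2-chloro-3,7,7-trimethyl-11-methylidenespiro[5.5]undecan-3-ol | C=C1C[C@@H](O[Si](C)(C)C(C)(C)C)[C@@H](Br)C(C)(C)[C@]12CC[C@@](C)(O)[C@@H](Cl)C2 | intermediate
24 | (2S,3R,6S,8S,9R)-2-bromo-8-chloro-1,1,9-trimethyl-5-methylidenespiro[5.5]undecane-3,9-diol (CNP0121782.1) | C=C1C[C@@H](O)[C@@H](Br)C(C)(C)[C@]12CC[C@@](C)(O)[C@@H](Cl)C2 | target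

**Totals**
Total step count: 17. Longest linear sequence: 17 steps (from 1).

**Steps most likely to fail**

Step 10. The excited enol may decay or fragment faster than it bonds to the congested alkene carbon, or the cyclobutane may close on the bromine/silyloxy face. The fallback replaces the enol by a dioxinone chromophore, which needs no tautomer and can be triplet-sensitised. It sets out from 9 and returns to the route at 15.
- The lithium dienolate of 2,2,6-trimethyl-4H-1,3-dioxin-4-one (LiN(iPr)2, THF, −78 °C) would add through its exocyclic carbon to 9 with the same anti sense to give the dioxinone aldol F1.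
- TBSOTf/2,6-lutidine would give the silyl ether F2.
- Irradiation (300 nm, MeCN/acetone, 0 °C) would give the cyclobutane-fused dioxanone photoadduct F3.
- MeLi (1 equiv, THF, −78 °C) would open the dioxanone carbonyl; on work-up the hemiketal loses acetone to release cyclobutanol 14, whose retro-aldol returns 15.

Step 12. The freed formyl group may be lost by retro-Claisen cleavage, the methyl ketone may condense onto the ring A ketone instead of the aldehyde, or the silyloxy group may be eliminated from ring A. The fallback avoids the free keto aldehyde by using the acetal itself as electrophile. It sets out from 15 and returns at 18, bypassing 16.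
- Kinetic deprotonation of the methyl ketone at CH3 (LiN(iPr)2, 1.05 equiv, THF, −78 °C; Me3SiCl) would give the trimethylsilyl enol ether F4.
- Me3SiOTf (cat.) in CH2Cl2 at −78 °C would ionise the dimethyl acetal and close ring B by an intramolecular Mukaiyama-type addition to the β-methoxy ketone F5.
- Pyrrolidinium acetate would eliminate methanol from F5 to give 18.

Step 16. The reagent may fail to engage the carbonyl screened by the spiro carbon, or its Lewis acidity may ionise the silyloxy or tertiary hydroxyl groups. The fallback is a two-stage Peterson olefination. It sets out from 22 and returns at the target 24, bypassing 23.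
- Me3SiCH2Li/CeCl3 (THF, −78 °C, excess to cover the free hydroxyl) would add to the ring A ketone without enolising it to give the β-hydroxysilane F6.
- Aqueous HF in MeCN would bring about the acidic Peterson elimination and remove the silyl ether in the same operation to give 24.

**Further compounds**
F1 | step 10 | 6-[(2R,3S)-3-bromo-5-(dimethoxymethyl)-2-hydroxy-4,4-dimethylhex-5-en-1-yl]-2,2-dimethyl-4H-1,3-dioxin-4-one | CC1(C)OC(=O)C=C(C[C@@H](O)[C@@H](Br)C(C)(C)C(=C)C(OC)OC)O1
F2 | step 10 | 6-[(2R,3S)-3-bromo-2-[(tert-butyldimethylsilyl)oxy]-5-(dimethoxymethyl)-4,4-dimethylhex-5-en-1-yl]-2,2-dimethyl-4H-1,3-dioxin-4-one | CC1(C)OC(=O)C=C(C[C@@H](O[Si](C)(C)C(C)(C)C)[C@@H](Br)C(C)(C)C(=C)C(OC)OC)O1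
F3 | step 10 | cyclobutane-fused 2,2-dimethyl-1,3-dioxan-4-one photoadduct (ring A carbons as in 14, dioxanone in place of hydroxyl and acetyl) | O1[C@@]23C[C@@H](O[Si](C)(C)C(C)(C)C)[C@@H](Br)C(C)(C)[C@]2(C(OC)OC)CC3C(=O)OC1(C)C
F4 | step 12 | (2S,4S,5R)-4-bromo-5-[(tert-butyldimethylsilyl)oxy]-2-(dimethoxymethyl)-3,3-dimethyl-2-[3-(trimethylsilyloxy)but-3-en-1-yl]cyclohexan-1-one | O=C1C[C@@H](O[Si](C)(C)C(C)(C)C)[C@@H](Br)C(C)(C)[C@@]1(CCC(=C)O[Si](C)(C)C)C(OC)OC
F5 | step 12 | (3R,4S,6S)-4-bromo-3-[(tert-butyldimethylsilyl)oxy]-7-methoxy-5,5-dimethylspiro[5.5]undecane-1,9-dione (C7 epimers) | O=C1C[C@@H](O[Si](C)(C)C(C)(C)C)[C@@H](Br)C(C)(C)[C@]12CCC(=O)CC2OC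
F6 | step 16 | β-hydroxysilane from addition of Me3SiCH2 to the ring A ketone of 22 (new carbinol centre undefined) | C[Si](C)(C)CC1(O)C[C@@H](O[Si](C)(C)C(C)(C)C)[C@@H](Br)C(C)(C)[C@]12CC[C@@](C)(O)[C@@H](Cl)C2
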